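I read this flask at 4.0 h, long after its own delta run has gone flat: from 40.0 min to 90.0 min, L goes from 29.1% to 29.5% and E from 70.2% to 70.6%, with X at 0%.

| setting | delta | epsilon | flask |
|---|---|---|---|
| X | 20 mM | 13 mM | 20 mM |
| Q | 1.3 equiv | 1.3 equiv | 1.30 equiv |
| Z | 1.5 equiv | 1.5 equiv | 1.50 equiv |
| remark | the very flask that is asked about, followed so far | run made earlier |  |
| time |  |  | 4.0 h |

- delta (time / min: L / %, E / %, X / %): 5.00: 17.0, 30.7, 51.3; 15.0: 26.2, 61.5, 10.1; 25.0: 28.5, 68.6, 1.6; 40.0: 29.1, 70.2, 0.1; 60.0: 28.3, 70.1, 0.8; 80.0: 29.2, 69.9, 0; 90.0: 29.5, 70.6, 0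
- epsilon (time / h: L / %, E / %, X / %): 0.500: 21.3, 75.9, 1.7; 1.00: 22.0, 76.8, 1.0; 1.50: 21.8, 77.2, 0.1; 2.50: 22.6, 77.2, 0; 3.00: 20.5, 77.4, 0.1; 4.00: 20.9, 76.9, 0

(standard deviation of a reading: 0.5 percentage points)

- ratio of L to E at 40 s
- ratio of L to E at 4.0 h
- which of L and E there is more of at 4.0 h

- as a solid, counted per litre of solution: Z
- the analysis behind the earlier runs scatters by 0.5 percentage points, standard deviation
- on the list of suspects stand: G -> D; Q + G -> L; J + G -> E; Z <-> J; X <-> G
- at the start none of Z is in solution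

One thing looks wrong. Epsilon has the same equivalents as delta, yet over their last 4 readings L/E is 0.278 in epsilon and 0.413 in delta.

So I divide the rate of L by the rate of E. Time and [G] drop out, and the instantaneous selectivity d[L]/d[E] goes as [Q]/[J], just as a copolymer's instantaneous composition follows its feed. At fixed equivalents [Q] follows the charge of X. If J stops at a solubility ceiling while solid Z remains, [J] does not follow the charge, and at fixed equivalents the plateau ratio goes about in proportion to it. I therefore carry the selectivity per charge, the plateau L/E divided by the starting [X]: 0.0207 mM⁻¹ from delta. The plateau read in epsilon stands at 0.672 of the one read in delta, and the charge of epsilon at 0.650 of the charge of delta.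

No Z is in solution at the start, so I take [J] to start at nil. In delta the increment from 5.00 min to 15.0 min reads 0.299, and the cumulative ratio at 5.00 min stands higher, at 0.554. I expect a ratio above 0.554 at 40 s, and 0.413 with E ahead at 4.0 h.

The forecast says 1.5, 0.415 and E ahead: "J appears capped at the same solubility in both runs".

The flask gives 1.61 at 40 s and 0.415 at 4.0 h, with E at 70.2% and L at 29.1%.

    G → D (k = 0.00740 s⁻¹)
    Q + G → L (k = 13.0 M⁻¹ s⁻¹)
    J + G → E (k = 72.0 M⁻¹ s⁻¹)
    Z ⇌ J, rate k4*(cs4 - [J]) while solid is left; crystals form when [J] > cs4 (solubility = 13.0 mM, k = 0.0140 s⁻¹)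
    X ⇌ G (K = 0.00280, k = 0.0140 s⁻¹)

At 4.00 h [J] stands at 13.0 mM with 9.89% of Z still solid, and 0.0207 mM⁻¹ times this charge of 20 mM reads 0.414. The neighbour with 80 mM of X, at the same equivalents, also holds [J] at 13.0 mM. There 0.0207 mM⁻¹ gives 1.66, and that flask stands at 1.69.

Readings and results were generated by integration on assumed constants; scatter was added.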